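**Remark on the chemistry (assumption):** atom numbers in the text are those of the furo[3,2-b]furan-2-one skeleton of the target (O1, C2, C3, C3a, O4, C5, C6, C6a). Compounds 11 and 12 are anomeric mixtures, which does not matter because the acetal carbon and its methyl-bearing neighbour both become sp2 in step 6.

## Retrosynthetic overview

1. The lactone ring is annulated last onto a preformed oxolane ring: C3–C3a by an Ireland–Claisen shift of the 2,3-dihydrofuran-3-yl acetate 15, and O1–C6a by iodolactonisation in the same flask; the iodine is then removed.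
2. Enabling feature: in the oxolane ring the methylene C6 sits between the ring-fusion carbon C6a and the fully substituted C5. A temporary oxygen on C6 can therefore deliver the acetate unit to C3a by allylic transposition (C3a=C6a enol ether becomes the C6=C6a alkene), and because C5 carries no hydrogen the 3-acyloxy-2,3-dihydrofuran cannot aromatise to a furan.
3. The C6–O ester bond, absent from the target, is a temporary tether: it relays the C5 configuration to C3a and is cleaved in the rearrangement. C6a then follows from the obligatory cis ring fusion.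
4. The oxolane ring is made first: D-proline cross-aldol of propanal with the α-silyloxy aldehyde 8, closure to a methyl furanoside, and elimination to the cyclic enol ether.
5. C5 and the side chain come from (R)-2-methylglycidol and a 9-phenylnonyl Grignard reagent.

Key step: step 8

## Route

Step 1
Reactants: 1 phenylmagnesium bromide; 2 1,9-dibromononane
Product: 3 (9-bromononyl)benzene
Conditions: FeCl3 (5 mol %), TMEDA, THF, 0 °C, slow addition of 1 to 2 (3 equiv)
Reagents that add atoms: none
Why: Iron-catalysed Kumada-type sp2–sp3 cross-coupling of an aryl Grignard reagent with a primary alkyl bromide should mono-arylate the dibromide when 2 is in threefold excess and 1 is added slowly; no stereocentre is involved.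

Step 2
Reactants: 3 (9-bromononyl)benzene; 4 [(2R)-2-methyloxiran-2-yl]methanol
Product: 6 (2S)-2-methyl-12-phenyldodecane-1,2-diol, via (9-phenylnonyl)magnesium bromide 5 (not isolated)
Conditions: Mg, THF, 50 °C; then 4 (0.45 equiv), CuI (10 mol %), THF, −30 → 0 °C; aq. NH4Cl
Reagents that add atoms: none
Why: Copper-catalysed SN2 opening of the 2,2-disubstituted epoxide by Grignard reagent 5 occurs at the unhindered CH2 terminus, so the quaternary carbinol centre of 4 is not touched and becomes C5 of the target with its configuration intact (the first equivalent of 5 is consumed by the hydroxyl proton).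

Step 3
Reactants: 6 (2S)-2-methyl-12-phenyldodecane-1,2-diol
Product: 7 (2S)-2-methyl-12-phenyl-1,2-bis(triethylsilyloxy)dodecane
Conditions: Et3SiOTf (2.5 equiv), 2,6-lutidine, CH2Cl2, −78 → 0 °C
Reagents that add atoms: triethylsilyl trifluoromethanesulfonate, CC[Si](CC)(CC)OS(=O)(=O)C(F)(F)F
Why: A silyl triflate with 2,6-lutidine silylates the primary and the hindered tertiary hydroxyl alike, which prepares the selective unmasking of the primary position in step 4.

Step 4
Reactants: 7 (2S)-2-methyl-12-phenyl-1,2-bis(triethylsilyloxy)dodecane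
Product: 8 (2S)-2-methyl-12-phenyl-2-(triethylsilyloxy)dodecanal
Conditions: (COCl)2, DMSO, CH2Cl2, −78 → −40 °C; Et3N, → 0 °C
Reagents that add atoms: none
Why: Under Swern conditions a primary triethylsilyl ether is cleaved and oxidised directly to the aldehyde while the tertiary silyl ether is inert, and the α-carbon is quaternary so it cannot epimerise.

Step 5
Reactants: 8 (2S)-2-methyl-12-phenyl-2-(triethylsilyloxy)dodecanal; 9 propanal
Product: 11 (2S,3S,4R)-5-methoxy-2,4-dimethyl-2-(10-phenyldecyl)oxolan-3-ol, via aldol adduct 10 (not isolated)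
Conditions: D-proline (20 mol %), DMF, 4 °C, 9 added over 24 h; then MeOH, CSA, 23 °C
Reagents that add atoms: methanol, CO
Why: Enamine catalysis by D-proline (direct cross-aldol reaction) uses propanal as donor and the non-enolisable 8 as acceptor, the hydrogen-bonded chair-like transition state of the catalyst fixing the new carbinol centre as 3S (anti to the α-methyl) largely independently of the neighbouring quaternary centre, and acid methanolysis then removes the silyl group and closes the methyl furanoside (Fischer-type acetalisation).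

Step 6
Reactants: 11 (2S,3S,4R)-5-methoxy-2,4-dimethyl-2-(10-phenyldecyl)oxolan-3-ol
Product: 13 {[(2S,3S)-2,4-dimethyl-2-(10-phenyldecyl)-2,3-dihydrofuran-3-yl]oxy}trimethylsilane, via silylated furanoside 12 (not isolated)
Conditions: Me3SiOTf (2.4 equiv), iPr2NEt (3 equiv), CH2Cl2, −20 → 23 °C
Reagents that add atoms: trimethylsilyl trifluoromethanesulfonate, C[Si](C)(C)OS(=O)(=O)C(F)(F)F
Why: Silyl triflate and a hindered amine first silylate the secondary hydroxyl and then convert the cyclic acetal into the enol ether (acetal-to-enol-ether elimination through the ring oxocarbenium ion), the only removable β-hydrogen being the one on the methyl-bearing carbon; the two stereocentres that matter are not involved.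

Step 7
Reactants: 13 {[(2S,3S)-2,4-dimethyl-2-(10-phenyldecyl)-2,3-dihydrofuran-3-yl]oxy}trimethylsilane
Product: 15 (2S,3S)-2,4-dimethyl-2-(10-phenyldecyl)-2,3-dihydrofuran-3-yl acetate, via dihydrofuranol 14 (not isolated)
Conditions: Bu4NF, THF, 0 °C; then Ac2O, Et3N, DMAP, 0 → 23 °C
Reagents that add atoms: acetic anhydride, CC(=O)OC(C)=O
Why: Fluoride desilylation and DMAP-catalysed acetylation in one basic flask install the acetate without exposing the acid-labile allylic alcohol 14 to isolation; no stereocentre is touched.

Step 8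
Reactants: 15 (2S,3S)-2,4-dimethyl-2-(10-phenyldecyl)-2,3-dihydrofuran-3-yl acetate
Product: 19 (3aR,5S,6S,6aS)-6-iodo-5,6a-dimethyl-5-(10-phenyldecyl)tetrahydrofuro[3,2-b]furan-2(3H)-one, via silyl ketene acetal 16 (not isolated), via trimethylsilyl ester 17 (not isolated), via dihydrofuranylacetic acid 18 (not isolated)
Conditions: LiN(iPr)2, Me3SiCl, THF, −78 → 40 °C; then I2, NaHCO3, THF–H2O, 0 °C
Reagents that add atoms: iodine, II
Why: Deprotonation of the acetate in the presence of Me3SiCl gives silyl ketene acetal 16, whose [3,3]-sigmatropic shift through a boat-like six-membered transition state forms C3–C3a on the ring face that carried the ester oxygen and moves the double bond to C6=C6a; iodine then closes carboxylate 18 onto the tertiary alkene carbon to form O1–C6a. The closest known reaction types are the ester-enolate (Ireland–Claisen) rearrangement of furanoid glycal esters and the iodolactonisation of γ,δ-unsaturated acids. The lactone ring closes 5-exo-trig on an iodonium ion by anti addition, and because the two-carbon tether spans adjacent ring atoms only the cis-fused bicycle can form. C3a is fixed by suprafacial chirality transfer from the temporary C6 acetoxy centre, which was placed cis to the phenyldecyl chain in step 5; C6a follows from the cis fusion, and the C6 iodide centre is removed in step 9. The step needs O-silylation and rearrangement to outrun ionisation of the allylic ester, which the basic medium and the electron-rich enol ether should secure, and Markovnikov closure, which the methyl group on C6a secures; the quaternary C5 excludes aromatisation to a furan, and the neutral iodine conditions leave the tertiary allylic C5–O4 bond intact where a protic acid would ionise it.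

Step 9
Reactants: 19 (3aR,5S,6S,6aS)-6-iodo-5,6a-dimethyl-5-(10-phenyldecyl)tetrahydrofuro[3,2-b]furan-2(3H)-one
Product: 20 plakortolide ether, (3aR,5S,6aR)-5,6a-dimethyl-5-(10-phenyldecyl)tetrahydrofuro[3,2-b]furan-2(3H)-one
Conditions: Bu3SnH, AIBN, PhMe, 80 °C
Reagents that add atoms: none
Why: Tin hydride radical-chain dehalogenation replaces the secondary iodide by hydrogen, since hydrogen transfer to the C6 radical is much faster than a 1,2-acyloxy shift, and the three remaining stereocentres are not affected.

## Compound list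

1 | phenylmagnesium bromide | Br[Mg]c1ccccc1 | starting material
2 | 1,9-dibromononane | BrCCCCCCCCCBr | starting material
3 | (9-bromononyl)benzene | BrCCCCCCCCCc1ccccc1 | intermediate
4 | [(2R)-2-methyloxiran-2-yl]methanol, (R)-2-methylglycidol | C[C@@]1(CO)CO1 | starting material
5 | (9-phenylnonyl)magnesium bromide | Br[Mg]CCCCCCCCCc1ccccc1 | intermediate
6 | (2S)-2-methyl-12-phenyldodecane-1,2-diol | C[C@](O)(CCCCCCCCCCc1ccccc1)CO | intermediate
7 | (2S)-2-methyl-12-phenyl-1,2-bis(triethylsilyloxy)dodecane | C[C@](O[Si](CC)(CC)CC)(CCCCCCCCCCc1ccccc1)CO[Si](CC)(CC)CC | intermediate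
8 | (2S)-2-methyl-12-phenyl-2-(triethylsilyloxy)dodecanal | C[C@](O[Si](CC)(CC)CC)(CCCCCCCCCCc1ccccc1)C=O | intermediate
9 | propanal | CCC=O | starting material
10 | (2R,3S,4S)-3-hydroxy-2,4-dimethyl-14-phenyl-4-(triethylsilyloxy)tetradecanal | C[C@](O[Si](CC)(CC)CC)(CCCCCCCCCCc1ccccc1)[C@@H](O)[C@@H](C)C=O | intermediate
11 | (2S,3S,4R)-5-methoxy-2,4-dimethyl-2-(10-phenyldecyl)oxolan-3-ol (both anomers) | C[C@]1(CCCCCCCCCCc2ccccc2)[C@@H](O)[C@@H](C)C(OC)O1 | intermediate
12 | {[(2S,3S,4R)-5-methoxy-2,4-dimethyl-2-(10-phenyldecyl)oxolan-3-yl]oxy}trimethylsilane (both anomers) | C[C@]1(CCCCCCCCCCc2ccccc2)[C@@H](O[Si](C)(C)C)[C@@H](C)C(OC)O1 | intermediate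
13 | {[(2S,3S)-2,4-dimethyl-2-(10-phenyldecyl)-2,3-dihydrofuran-3-yl]oxy}trimethylsilane | C[C@]1(CCCCCCCCCCc2ccccc2)[C@@H](O[Si](C)(C)C)C(C)=CO1 | intermediate
14 | (2S,3S)-2,4-dimethyl-2-(10-phenyldecyl)-2,3-dihydrofuran-3-ol | C[C@]1(CCCCCCCCCCc2ccccc2)[C@@H](O)C(C)=CO1 | intermediate
15 | (2S,3S)-2,4-dimethyl-2-(10-phenyldecyl)-2,3-dihydrofuran-3-yl acetate | C[C@]1(CCCCCCCCCCc2ccccc2)[C@@H](OC(C)=O)C(C)=CO1 | intermediate
16 | 1-{[(2S,3S)-2,4-dimethyl-2-(10-phenyldecyl)-2,3-dihydrofuran-3-yl]oxy}-1-(trimethylsilyloxy)ethene | C[C@]1(CCCCCCCCCCc2ccccc2)[C@@H](OC(=C)O[Si](C)(C)C)C(C)=CO1 | intermediate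
17 | trimethylsilyl 2-[(2R,5S)-3,5-dimethyl-5-(10-phenyldecyl)-2,5-dihydrofuran-2-yl]acetate | C[C@]1(CCCCCCCCCCc2ccccc2)C=C(C)[C@@H](CC(=O)O[Si](C)(C)C)O1 | intermediate
18 | 2-[(2R,5S)-3,5-dimethyl-5-(10-phenyldecyl)-2,5-dihydrofuran-2-yl]acetic acid (present as its sodium salt) | C[C@]1(CCCCCCCCCCc2ccccc2)C=C(C)[C@@H](CC(=O)O)O1 | intermediate
19 | (3aR,5S,6S,6aS)-6-iodo-5,6a-dimethyl-5-(10-phenyldecyl)tetrahydrofuro[3,2-b]furan-2(3H)-one | C[C@]1(CCCCCCCCCCc2ccccc2)[C@H](I)[C@@]2(C)OC(=O)C[C@H]2O1 | intermediate
20 | plakortolide ether, (3aR,5S,6aR)-5,6a-dimethyl-5-(10-phenyldecyl)tetrahydrofuro[3,2-b]furan-2(3H)-one | C[C@]1(CCCCCCCCCCc2ccccc2)C[C@@]2(C)OC(=O)C[C@H]2O1 | target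

## Step count and risks

Total steps: 9. Longest linear sequence: 9 steps (1 and 2 to 20).

Steps most likely to fail:

**Step 5.** The self-aldol reaction of propanal may outrun addition to the hindered α-quaternary acceptor, and the facial selectivity may erode. Fallback: setting out from aldehyde 8, asymmetric crotylboration with (E)-crotyldiisopinocampheylborane F1 is used instead. F1 is generated in the flask from trans-2-butene, n-BuLi, KOtBu, (−)-Ipc2BOMe and BF3·OEt2 in THF at −78 °C, and the reaction is worked up with NaBO3. This should give the anti homoallylic alcohol (3S,4S,5S)-3,5-dimethyl-15-phenyl-5-(triethylsilyloxy)pentadec-1-en-4-ol F2 under reagent control. Ozonolysis of F2 (O3, CH2Cl2–MeOH, −78 °C; Me2S) returns to the route at aldol adduct 10, which is closed to 11 by the acid methanolysis of step 5.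

**Step 6.** The silyl triflate may cleave the ring C–O bond of the furanoside instead of the methoxy group, or ionise the allylic C–O bond of the product. Fallback: setting out from 11, the anomeric methoxy group is exchanged for a sulfone (PhSO2H, CaCl2, CH2Cl2) to give (2S,3S,4R)-5-(benzenesulfonyl)-2,4-dimethyl-2-(10-phenyldecyl)oxolan-3-ol F3. Base-induced loss of benzenesulfinate (DBU, PhMe, 80 °C) then gives the enol ether without any Lewis acid and returns to the route at dihydrofuranol 14, which is acetylated to 15 as in the second half of step 7.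

**Step 8.** C-silylation or ketene loss from the acetate enolate, or ionisation of the allylic ester with allylic scrambling, may compete with the sigmatropic shift. Fallback: setting out from 15, Tsuji–Trost allylic alkylation with sodium dimethyl malonate (Pd(PPh3)4, THF) is used. Ionisation and attack both occur with inversion on zerovalent palladium, so the carbon nucleophile enters the unhindered enol-ether terminus on the face the acetate left, giving dimethyl 2-[(2R,5S)-3,5-dimethyl-5-(10-phenyldecyl)-2,5-dihydrofuran-2-yl]propanedioate F4. Krapcho demethoxycarbonylation (LiCl, wet DMSO, 140 °C) gives methyl 2-[(2R,5S)-3,5-dimethyl-5-(10-phenyldecyl)-2,5-dihydrofuran-2-yl]acetate F5, and saponification (LiOH, THF–H2O) returns to the route at acid 18, which is iodolactonised (I2, NaHCO3) to 19.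

## Further compounds

F1 | step 5 | (E)-crotyldiisopinocampheylborane (from (−)-Ipc2BOMe) | C/C=C/CB([C@@H]1C[C@@H]2C[C@H]([C@H]1C)C2(C)C)[C@@H]1C[C@@H]2C[C@H]([C@H]1C)C2(C)C
F2 | step 5 | (3S,4S,5S)-3,5-dimethyl-15-phenyl-5-(triethylsilyloxy)pentadec-1-en-4-ol | C[C@](O[Si](CC)(CC)CC)(CCCCCCCCCCc1ccccc1)[C@@H](O)[C@@H](C)C=C
F3 | step 6 | (2S,3S,4R)-5-(benzenesulfonyl)-2,4-dimethyl-2-(10-phenyldecyl)oxolan-3-ol | C[C@]1(CCCCCCCCCCc2ccccc2)[C@@H](O)[C@@H](C)C(S(=O)(=O)c2ccccc2)O1
F4 | step 8 | dimethyl 2-[(2R,5S)-3,5-dimethyl-5-(10-phenyldecyl)-2,5-dihydrofuran-2-yl]propanedioate | C[C@]1(CCCCCCCCCCc2ccccc2)C=C(C)[C@@H](C(C(=O)OC)C(=O)OC)O1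
F5 | step 8 | methyl 2-[(2R,5S)-3,5-dimethyl-5-(10-phenyldecyl)-2,5-dihydrofuran-2-yl]acetate | C[C@]1(CCCCCCCCCCc2ccccc2)C=C(C)[C@@H](CC(=O)OC)O1
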